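The upper flavan is not closed as a pyran. Its ring C (O1, C2, C3, C4, C4a, C8a) is grown from a 2-aryl-2,3-dihydrobenzofuran by a one-carbon ring expansion. A catalytic asymmetric carbene C–H insertion sets C2; the derived trans 3-(mesyloxymethyl)dihydrobenzofuran ionises with participation of C4a, the ring A carbon ortho to O1 and para to the 7-oxygen. Water opens the spiro phenonium ion at the ring carbon, so in one operation the aryl shift makes the six-membered ring and sets C3 by inversion, trans to C2. C4 oxidation, Friedel–Crafts union with C8-blocked epicatechin at its C6 and hydrogenolysis complete the route.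

Key step: step 8

Remark: in step 6 the R-configured dirhodium carboxylate is assumed to give the 2S product (the S-ligand being taken to give the 2R series); if the induction proves opposite, the enantiomeric catalyst is used.

**Lower unit**

Step 1
Reactants: 1 (−)-epicatechin
Product: 2 (2R,3R)-5,7-bis(benzyloxy)-2-[3,4-bis(benzyloxy)phenyl]chroman-3-ol
Conditions: BnBr (4.2 equiv), K2CO3, DMF, 0 °C to rt, argon
Reagents that add atoms: benzyl bromide, BrCc1ccccc1
Why: Williamson etherification: carbonate deprotonates only the four phenols, so the secondary 3-OH stays free and neither stereocentre is touched.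

Step 2
Reactants: 2 tetra-O-benzylepicatechin
Product: 3 (2R,3R)-5,7-bis(benzyloxy)-2-[3,4-bis(benzyloxy)phenyl]-8-bromochroman-3-ol
Conditions: NBS (1.05 equiv), CH2Cl2, −78 °C to rt
Reagents that add atoms: N-bromosuccinimide, O=C1CCC(=O)N1Br
Why: Electrophilic aromatic bromination of the phloroglucinol-type ring A, which in benzylated flavan-3-ols takes place at the more reactive C8, so that bromine blocks C8 and leaves C6 as the only nucleophilic carbon for step 10.

**Upper unit**

Step 3
Reactants: 4 methyl 2-(2,4-dihydroxyphenyl)acetate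
Product: 5 methyl 2-[4-(benzyloxy)-2-hydroxyphenyl]acetate
Conditions: BnBr (1.0 equiv), K2CO3 (1.05 equiv), acetone, rt
Reagents that add atoms: benzyl bromide, BrCc1ccccc1
Why: Williamson etherification with one equivalent of halide should go mainly to the unhindered 4-OH, because the 2-OH is flanked by the CH2CO2Me group and hydrogen-bonded to the ester carbonyl; minor 2-O and bis-ethers are removed by chromatography.

Step 4
Reactants: 5 methyl 2-[4-(benzyloxy)-2-hydroxyphenyl]acetate, 6 4-(benzyloxy)benzyl chloride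
Product: 7 methyl 2-[4-(benzyloxy)-2-{[4-(benzyloxy)benzyl]oxy}phenyl]acetate
Conditions: K2CO3, n-Bu4NI (cat.), DMF, 50 °C
Reagents that add atoms: none
Why: Williamson etherification of the remaining phenol (iodide catalysis through the benzylic iodide) installs the O–CH2–aryl unit that becomes C2 and ring B.

Step 5
Reactants: 7 methyl 2-[4-(benzyloxy)-2-{[4-(benzyloxy)benzyl]oxy}phenyl]acetate
Product: 8 methyl 2-[4-(benzyloxy)-2-{[4-(benzyloxy)benzyl]oxy}phenyl]-2-diazoacetate
Conditions: p-ABSA (1.3 equiv), DBU (1.5 equiv), MeCN, 0 °C to rt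
Reagents that add atoms: 4-acetamidobenzenesulfonyl azide, CC(=O)Nc1ccc(cc1)S(=O)(=O)N=[N+]=[N-]
Why: Regitz diazo transfer to the DBU enolate of the arylacetate gives the donor/acceptor diazo ester.

Step 6
Reactants: 8 methyl 2-[4-(benzyloxy)-2-{[4-(benzyloxy)benzyl]oxy}phenyl]-2-diazoacetate
Product: 10 methyl (2S,3S)-6-(benzyloxy)-2-[4-(benzyloxy)phenyl]-2,3-dihydro-1-benzofuran-3-carboxylate (trans ester), via cis ester 9 (not isolated)
Conditions: Rh2(R-PTTL)4 [dirhodium tetrakis(N-phthaloyl-(R)-tert-leucinate)] (1 mol %), toluene, −60 °C; then NaOMe (0.3 equiv), MeOH, 0 °C to rt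
Reagents that add atoms: none
Why: Dirhodium-carbene 1,5-C–H insertion into the O–CH2–aryl group closes the dihydrobenzofuran, the chiral carboxylate ligands distinguishing the two enantiotopic benzylic hydrogens to set C2 (S) in the cis ester 9, and catalytic methoxide then epimerises the acidic C3–H to the thermodynamically favoured trans ester without touching C2.

Step 7
Reactants: 10 trans ester
Product: 11 [(2S,3R)-6-(benzyloxy)-2-[4-(benzyloxy)phenyl]-2,3-dihydro-1-benzofuran-3-yl]methanol
Conditions: LiAlH4, THF, 0 °C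
Reagents that add atoms: none
Why: Hydride reduction of the ester to the primary alcohol; both stereocentres are retained (the C3 descriptor changes only through priorities).

Step 8
Reactants: 11 [(2S,3R)-6-(benzyloxy)-2-[4-(benzyloxy)phenyl]-2,3-dihydro-1-benzofuran-3-yl]methanol
Product: 14 (2R,3S)-7-(benzyloxy)-2-[4-(benzyloxy)phenyl]chroman-3-ol, via mesylate 12 (not isolated), via phenonium ion 13 (not isolated)
Conditions: MsCl, Et3N, CH2Cl2, 0 °C; then HFIP–H2O (9:1), 2,6-lutidine, 40 °C
Reagents that add atoms: water, O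
Why: Anchimerically assisted solvolysis with a 1,2-aryl shift (Wagner–Meerwein rearrangement through a phenonium ion): as the primary mesylate ionises in the strongly ionising, weakly nucleophilic medium, the π-lobe of C4a (ortho to O1, para to the 7-benzyloxy group) bonds to the exocyclic CH2 to give the spiro-cyclopropyl arenium ion 13, which water opens at the ring carbon with cleavage of the old C3–C4a bond. The closest known reactions are the solvolytic and Demjanov ring enlargements of indan-1-ylmethyl derivatives to 2-tetralyl products and the rearranging solvolyses of 2-(alkoxyaryl)ethyl sulfonates. The pyran ring is not closed by a cyclisation but arises by ring enlargement: a 3-exo ipso attack gives the spiro three-membered ring and its fusion bond is then broken, which turns the five-membered ring (O1, C2, C3, C4a, C8a) into the six-membered ring (O1, C2, C3, C4, C4a, C8a) and relieves the strain of the bicyclic ion. The new C3 stereocentre is set by substrate stereospecificity: water enters anti to the departing C4a, so C3 is inverted and the (2S,3R)-trans precursor should give the 3-OH trans to the 2-aryl group (2R,3S; C2 itself is untouched and its descriptor changes only through priorities). The step needs aryl participation to win over a hydride shift from C3, over migration of the ring C2–C3 bond and over direct displacement, and it needs opening at the secondary carbon; the doubly oxygen-activated ipso carbon, the in-plane C2–C3 bond (whose migration would leave a cation orthogonal to the π system), the β-branched primary centre in a non-nucleophilic solvent and the strain relief on breaking the fusion bond should secure this, and attack at CH2 only returns 11. 2,6-Lutidine keeps the medium neutral so that the acid-labile benzylic C2–O1 bond is not ionised.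

Step 9
Reactants: 14 (2R,3S)-7-(benzyloxy)-2-[4-(benzyloxy)phenyl]chroman-3-ol
Product: 15 (2R,3S,4S)-7-(benzyloxy)-2-[4-(benzyloxy)phenyl]-4-(2-ethoxyethoxy)chroman-3-ol
Conditions: DDQ (2 equiv), 2-ethoxyethanol (5 equiv), CH2Cl2, rt
Reagents that add atoms: 2-ethoxyethanol, CCOCCO
Why: Oxidative benzylic functionalisation: DDQ abstracts hydride from C4 (benzylic to ring A, conjugated with O1 and the para 7-benzyloxy group) and the alcohol traps the cation, expected mainly on the β-face (4S); ring B with one oxygen is the poorer donor, so C2–H should be spared, and the C4 configuration is lost again on ionisation in step 10.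

**Union and deprotection**

Step 10
Reactants: 15 (2R,3S,4S)-4-(2-ethoxyethoxy)flavan-3-ol, 3 8-bromo-tetra-O-benzylepicatechin
Product: 16 (2R,3S,4S)-7-(benzyloxy)-2-[4-(benzyloxy)phenyl]-4-[(2R,3R)-5,7-bis(benzyloxy)-2-[3,4-bis(benzyloxy)phenyl]-8-bromo-3-hydroxychroman-6-yl]chroman-3-ol
Conditions: 3 (3 equiv), TMSOTf (0.2 equiv), CH2Cl2, −78 to −30 °C
Reagents that add atoms: none
Why: Lewis acid-promoted Friedel–Crafts coupling through the flavan-4-yl cation: TMSOTf ionises the chelating 4-alkoxy group and C6 of 3, its only free nucleophilic carbon, attacks from the α-face, anti to the 3-OH, to give the 3,4-trans (4S) interflavan bond, while excess 3 suppresses self-condensation of 15.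

Step 11
Reactants: 16 protected dimer
Product: 17 (2R,3S,4S)-2-(4-hydroxyphenyl)-4-[(2R,3R)-2-(3,4-dihydroxyphenyl)-3,5,7-trihydroxychroman-6-yl]chroman-3,7-diol (the target)
Conditions: H2 (1 atm), Pd(OH)2/C, Et3N, THF–MeOH–H2O, rt
Reagents that add atoms: none
Why: Catalytic hydrogenolysis cleaves the six benzyl ethers and the aryl C–Br bond in one operation, Et3N taking up HBr so that the acid-labile interflavan bond is not exposed to acid; no stereocentre is involved.

**Compound list**

1 | (−)-epicatechin | O[C@@H]1Cc2c(O)cc(O)cc2O[C@@H]1c1ccc(O)c(O)c1 | starting material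
2 | (2R,3R)-5,7-bis(benzyloxy)-2-[3,4-bis(benzyloxy)phenyl]chroman-3-ol | O[C@@H]1Cc2c(OCc3ccccc3)cc(OCc3ccccc3)cc2O[C@@H]1c1ccc(OCc2ccccc2)c(OCc2ccccc2)c1 | intermediate
3 | (2R,3R)-5,7-bis(benzyloxy)-2-[3,4-bis(benzyloxy)phenyl]-8-bromochroman-3-ol | O[C@@H]1Cc2c(OCc3ccccc3)cc(OCc3ccccc3)c(Br)c2O[C@@H]1c1ccc(OCc2ccccc2)c(OCc2ccccc2)c1 | intermediate
4 | methyl 2-(2,4-dihydroxyphenyl)acetate | COC(=O)Cc1ccc(O)cc1O | starting material
5 | methyl 2-[4-(benzyloxy)-2-hydroxyphenyl]acetate | COC(=O)Cc1ccc(OCc2ccccc2)cc1O | intermediate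
6 | 4-(benzyloxy)benzyl chloride | ClCc1ccc(OCc2ccccc2)cc1 | starting material
7 | methyl 2-[4-(benzyloxy)-2-{[4-(benzyloxy)benzyl]oxy}phenyl]acetate | COC(=O)Cc1ccc(OCc2ccccc2)cc1OCc1ccc(OCc2ccccc2)cc1 | intermediate
8 | methyl 2-[4-(benzyloxy)-2-{[4-(benzyloxy)benzyl]oxy}phenyl]-2-diazoacetate | COC(=O)C(=[N+]=[N-])c1ccc(OCc2ccccc2)cc1OCc1ccc(OCc2ccccc2)cc1 | intermediate
9 | methyl (2S,3R)-6-(benzyloxy)-2-[4-(benzyloxy)phenyl]-2,3-dihydro-1-benzofuran-3-carboxylate (cis ester, not isolated) | COC(=O)[C@@H]1c2ccc(OCc3ccccc3)cc2O[C@@H]1c1ccc(OCc2ccccc2)cc1 | intermediate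
10 | methyl (2S,3S)-6-(benzyloxy)-2-[4-(benzyloxy)phenyl]-2,3-dihydro-1-benzofuran-3-carboxylate (trans ester) | COC(=O)[C@H]1c2ccc(OCc3ccccc3)cc2O[C@@H]1c1ccc(OCc2ccccc2)cc1 | intermediate
11 | [(2S,3R)-6-(benzyloxy)-2-[4-(benzyloxy)phenyl]-2,3-dihydro-1-benzofuran-3-yl]methanol (trans) | OC[C@H]1c2ccc(OCc3ccccc3)cc2O[C@@H]1c1ccc(OCc2ccccc2)cc1 | intermediate
12 | [(2S,3R)-6-(benzyloxy)-2-[4-(benzyloxy)phenyl]-2,3-dihydro-1-benzofuran-3-yl]methyl methanesulfonate (not isolated) | CS(=O)(=O)OC[C@H]1c2ccc(OCc3ccccc3)cc2O[C@@H]1c1ccc(OCc2ccccc2)cc1 | intermediate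
13 | phenonium ion: spiro-cyclopropyl arenium cation in which C4a is bonded to both C3 and the former CH2, drawn as its O1-oxocarbenium form, mesylate counter-ion (not isolated) | C1[C@@H]2[C@@H](c3ccc(OCc4ccccc4)cc3)[O+]=C3C=C(OCc4ccccc4)C=C[C@@]123.CS(=O)(=O)[O-] | intermediate
14 | (2R,3S)-7-(benzyloxy)-2-[4-(benzyloxy)phenyl]chroman-3-ol (7,4'-di-O-benzylguibourtinidol) | O(Cc1ccccc1)c1ccc([C@H]2Oc3cc(OCc4ccccc4)ccc3C[C@@H]2O)cc1 | intermediate
15 | (2R,3S,4S)-7-(benzyloxy)-2-[4-(benzyloxy)phenyl]-4-(2-ethoxyethoxy)chroman-3-ol | O(Cc1ccccc1)c1ccc([C@H]2Oc3cc(OCc4ccccc4)ccc3[C@H](OCCOCC)[C@@H]2O)cc1 | intermediate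
16 | (2R,3S,4S)-7-(benzyloxy)-2-[4-(benzyloxy)phenyl]-4-[(2R,3R)-5,7-bis(benzyloxy)-2-[3,4-bis(benzyloxy)phenyl]-8-bromo-3-hydroxychroman-6-yl]chroman-3-ol | C(c1ccccc1)Oc1ccc([C@H]2Oc3cc(OCc4ccccc4)ccc3[C@@H](c3c(OCc4ccccc4)c(Br)c4c(c3OCc3ccccc3)C[C@@H](O)[C@@H](c3ccc(OCc5ccccc5)c(OCc5ccccc5)c3)O4)[C@@H]2O)cc1 | intermediate
17 | (2R,3S,4S)-2-(4-hydroxyphenyl)-4-[(2R,3R)-2-(3,4-dihydroxyphenyl)-3,5,7-trihydroxychroman-6-yl]chroman-3,7-diol | Oc1ccc([C@H]2Oc3cc(O)ccc3[C@@H](c3c(O)cc4c(c3O)C[C@@H](O)[C@@H](c3ccc(O)c(O)c3)O4)[C@@H]2O)cc1 | target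

**Step count and risks**

Total steps: 11. Longest linear sequence: 9 steps (4 to 17, steps 3 to 11).

Steps most likely to fail:

Step 8 (ring enlargement). The ionisation may be diverted by a 1,2-hydride shift from C3 (ending, after proton loss, in a 3-methyl-2-arylbenzofuran), by direct displacement at the primary carbon without rearrangement, or by opening of the bridged ion at CH2. The fallback is a deaminative (Demjanov) ring enlargement that sets out from 10. Ammonolysis (NH3 in MeOH, 60 °C) should give (2S,3S)-6-(benzyloxy)-2-[4-(benzyloxy)phenyl]-2,3-dihydro-1-benzofuran-3-carboxamide F1. LiAlH4 in THF at reflux should give the trans 3-(aminomethyl)dihydrobenzofuran F2. NaNO2 in aqueous AcOH at 0 °C then diazotises F2; loss of N2 is irreversible and needs no solvent nucleophile, C4a migrates as before, and water captures the ion at C3, which comes back to the route at 14.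

Step 9 (C4 oxidation). Hydride abstraction at C4 of the 5-deoxy ring A may be slow, and oxidation at C2–H (a para-alkoxybenzylic ether position) may compete and open the pyran ring. The fallback sets out from 14. Acetylation (Ac2O, pyridine) gives (2R,3S)-7-(benzyloxy)-2-[4-(benzyloxy)phenyl]chroman-3-yl acetate F3. Benzylic acetoxylation with Pb(OAc)4 in benzene (a ligand-transfer oxidation in place of hydride abstraction) gives the 3,4-diacetate F4 as a C4 epimer mixture. BF3·OEt2-promoted coupling of F4 with 3, now under neighbouring-group control by the 3-acetoxy group (acetoxonium ion on the β-face), gives the 3-O-acetyl dimer F5. K2CO3 in MeOH–THF removes the acetate and comes back to the route at 16.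

Step 10 (coupling). Self-condensation of 15 through C6 or C8 of its own ring A, slow attack by the hindered C6 of 3, and incomplete α-facial selectivity may erode the step. The fallback sets out from 15. Exchange of the 4-alkoxy group for sulfur (BnSH, BF3·OEt2, CH2Cl2, −20 °C) gives the 4α-benzylsulfanyl flavan-3-ol F6. Thiophilic activation of F6 with AgBF4 in THF at 0 °C in the presence of 3 forms the interflavan bond under neutral conditions and comes back to the route at 16.

Further compounds
F1 | step 8 | (2S,3S)-6-(benzyloxy)-2-[4-(benzyloxy)phenyl]-2,3-dihydro-1-benzofuran-3-carboxamide | NC(=O)[C@H]1c2ccc(OCc3ccccc3)cc2O[C@@H]1c1ccc(OCc2ccccc2)cc1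
F2 | step 8 | [(2S,3R)-6-(benzyloxy)-2-[4-(benzyloxy)phenyl]-2,3-dihydro-1-benzofuran-3-yl]methanamine | NC[C@H]1c2ccc(OCc3ccccc3)cc2O[C@@H]1c1ccc(OCc2ccccc2)cc1
F3 | step 9 | (2R,3S)-7-(benzyloxy)-2-[4-(benzyloxy)phenyl]chroman-3-yl acetate | O(Cc1ccccc1)c1ccc([C@H]2Oc3cc(OCc4ccccc4)ccc3C[C@@H]2OC(C)=O)cc1
F4 | step 9 | (2R,3R)-7-(benzyloxy)-2-[4-(benzyloxy)phenyl]chroman-3,4-diyl diacetate (C4 epimers) | O(Cc1ccccc1)c1ccc([C@H]2Oc3cc(OCc4ccccc4)ccc3C(OC(C)=O)[C@@H]2OC(C)=O)cc1
F5 | step 9 | 3-O-acetate of 16 (acetate on the 3-OH of the upper unit) | C(c1ccccc1)Oc1ccc([C@H]2Oc3cc(OCc4ccccc4)ccc3[C@@H](c3c(OCc4ccccc4)c(Br)c4c(c3OCc3ccccc3)C[C@@H](O)[C@@H](c3ccc(OCc5ccccc5)c(OCc5ccccc5)c3)O4)[C@@H]2OC(C)=O)cc1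
F6 | step 10 | 7-(benzyloxy)-2-[4-(benzyloxy)phenyl]-4α-(benzylsulfanyl)chroman-3-ol (2,3-trans-3,4-trans) | O(Cc1ccccc1)c1ccc([C@H]2Oc3cc(OCc4ccccc4)ccc3[C@@H](SCc3ccccc3)[C@@H]2O)cc1
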